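**Retrosynthetic overview** (iridoid-type locants: ring C-5 bears the C3 side chain, C-6 is the ring CH2, C-7 carries the O-acyl group, C-8 the CH3, C-9 the CH2OH carbon C-1; side-chain C-4 carries C-3H2OH and C-11H2O-acyl)
1. Both ester C–O bonds are cut: core diol 15 (C-1 and C-3 hydroxyls as TBS ethers) plus two equivalents of one acid 25, in which the enal is a dimethyl acetal and the CH2CHO arm is a CH2CH2OTES group; the ring ester is formed with inversion.
2. The cyclopentane is closed at C-5–C-6 by intramolecular Michael addition of a methyl ketone enolate (C-6/C-7) onto an (E)-2-(benzyloxymethyl)enoate (C-5=C-4); lactonisation (C-1–O–C-3) and equilibration follow in the same flask.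
3. Enabling feature: C-7, C-8, C-9 and C-5 carry their substituents all-trans (all pseudo-equatorial); C-6 is α to oxygenated C-7 and C-5 is β to the C-3 carboxyl. In the trans-fused δ-lactone the equatorial C-11 arm is exactly the target C-4 configuration, so the single C-9 centre relays C-5, C-8 and C-4 in one event.
4. Ring order: γ-butyrolactone (temporary, carries C-9 from a Rh-catalysed vinylation; opened by MeLi), then cyclopentanone, then trans-fused δ-lactone (temporary, reduced to the C-1/C-3 diol); C-7 is set by L-Selectride and inverted in the Mitsunobu esterification.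
5. Acid 25: Rh/BINAP conjugate addition of the alkenylborate from (Z)-2-iodobut-2-enal acetal to 5,6-dihydro-2H-pyran-2-one sets the acyl stereocentre and the E geometry; the aldehydes are released last.

Key step: step 6

Assumption: the facial sense of the two Rh/BINAP conjugate additions (steps 1 and 12) is assigned by analogy with cyclic enones and enoates; if the sense proves opposite, the antipodal ligand is used and nothing else changes.

**Route**

Step 1
Reactants: 1 furan-2(5H)-one
Product: 2 (4R)-4-ethenyloxolan-2-one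
Conditions: CH2=CHBF3K (2 equiv), [Rh(cod)2]BF4 (3 mol %), (R)-BINAP, toluene/H2O, 100 °C
Reagents that add atoms: potassium vinyltrifluoroborate, C=C[B-](F)(F)F.[K+]
Why: Rh/BINAP-catalysed asymmetric conjugate addition (Hayashi–Miyaura type) of an alkenylboron reagent to an unsaturated lactone; the ligand is expected to direct the vinyl group to the face that gives the R centre, the only stereocentre of the core that is set by catalysis.

Step 2
Reactants: 2 (4R)-4-ethenyloxolan-2-one
Product: 3 (3S,4S)-4-ethenyl-3-methyloxolan-2-one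
Conditions: LDA, THF, −78 °C; MeI, −78 → −40 °C
Reagents that add atoms: iodomethane, CI
Why: lactone enolate alkylation, expected anti to the β-vinyl group; this carbon is re-equilibrated in step 6, so its configuration here is of no consequence.

Step 3
Reactants: 3 (3S,4S)-4-ethenyl-3-methyloxolan-2-one
Product: 4 (3S,4S)-4-(hydroxymethyl)-3-methylhex-5-en-2-one (in equilibrium with its cyclic hemiketal)
Conditions: MeLi (1.05 equiv), THF, −78 °C; aq. NH4Cl
Reagents that add atoms: methyllithium, [Li]C
Why: mono-addition of an organolithium to a γ-lactone; the lithium lactolate should persist at −78 °C and give the methyl ketone on work-up.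

Step 4
Reactants: 5 benzyl (triphenyl-λ5-phosphanylidene)acetate (2 equiv); 6 benzyl chloromethyl ether
Product: 7 benzyl 3-(benzyloxy)-2-(triphenyl-λ5-phosphanylidene)propanoate
Conditions: CH2Cl2, 0 °C → rt; filtration of the phosphonium chloride
Reagents that add atoms: none
Why: C-alkylation of a stabilised ylide by a reactive α-chloro ether followed by transylidation, the second equivalent of 5 acting as base.

Step 5
Reactants: 4 (3S,4S)-4-(hydroxymethyl)-3-methylhex-5-en-2-one; 7 benzyl 3-(benzyloxy)-2-(triphenyl-λ5-phosphanylidene)propanoate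
Product: 9 benzyl (2E,4S,5S)-2-[(benzyloxy)methyl]-4-(hydroxymethyl)-5-methyl-6-oxohept-2-enoate, via aldehyde 8 (not isolated)
Conditions: O3, CH2Cl2, −78 °C; PPh3, −78 → 0 °C; then 7 (2.5 equiv, the excess also takes up the formaldehyde), CH2Cl2, rt
Reagents that add atoms: none
Why: ozonolysis of the terminal alkene and in-situ Wittig olefination with an α-branched stabilised ylide, which should give the (E)-enoate (ester trans to the chain); the neutral medium should preserve the α-stereocentre of 8.

Step 6
Reactants: 9 benzyl (2E,4S,5S)-2-[(benzyloxy)methyl]-4-(hydroxymethyl)-5-methyl-6-oxohept-2-enoate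
Product: 11 (4R,4aR,7R,7aS)-4-[(benzyloxy)methyl]-7-methylhexahydrocyclopenta[c]pyran-3,6-dione, via Michael adduct 10 (not isolated)
Conditions: KOt-Bu (0.3 equiv), THF/t-BuOH (10:1), 0.02 M, 0 °C → rt; AcOH quench
Reagents that add atoms: none
Why: Catalytic alkoxide reversibly forms the methyl-ketone enolate, whose CH2 terminus adds to the β-carbon of the (E)-enoate, and the resulting ester enolate is protonated (10); the closest known reaction type is the base-mediated intramolecular Michael addition of a ketone enolate to an unsaturated ester giving a trans-1,2-disubstituted cyclopentane. The cyclopentanone closes through the new C–C bond in the 5-exo-trig (5-enolexo) mode, and the δ-lactone then closes 6-exo-trig by attack of the ring CH2O– on the benzyl ester with loss of benzyl alcohol. The ring carbon that receives the side chain should be set trans to the neighbouring CH2OH-bearing carbon (the only stereocentre of 9 that matters) through a chair-like transition state with that CH2OH pseudo-equatorial, reinforced by allylic strain between the allylic C–H and the cis-CH2OBn group. The methyl-bearing carbon (α to the ketone) and the CH(CH2OBn) carbon (α to the lactone carbonyl) should then equilibrate by enolisation under the same base to the pseudo-equatorial positions, which on the trans-fused bicycle are the target configurations. The step needs regioselectivity between the two enolates (only the CH3 enolate can form a five-membered ring, the other would give a cyclopropane), a trans ring fusion (secured by the E geometry, which keeps the ester away from the CH2OH until the carbocycle exists, since a lactone closed first would force a cis fusion) and retention of the β-benzyloxy group (the protic co-solvent should reprotonate the enolates much faster than they expel benzyloxide, and with a benzyl ester the liberated alkoxide matches the ether, so any exchange is degenerate).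

Step 7
Reactants: 11 (4R,4aR,7R,7aS)-4-[(benzyloxy)methyl]-7-methylhexahydrocyclopenta[c]pyran-3,6-dione
Product: 13 (1S,2R,3S,4R)-4-[(2S)-1-(benzyloxy)-3-hydroxypropan-2-yl]-3-(hydroxymethyl)-2-methylcyclopentan-1-ol, via hydroxy lactone 12 (not isolated)
Conditions: L-Selectride (1.1 equiv), THF, −78 °C; then LiBH4 (3 equiv), MeOH (3 equiv), 0 °C → rt; aq. Rochelle salt
Reagents that add atoms: none
Why: the bulky hydride should attack the cyclopentanone anti to the α-methyl group and give the alcohol cis to methyl (the epimer required for the invertive esterification of step 14), after which LiBH4 reduces the δ-lactone to the diol.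

Step 8
Reactants: 13 (1S,2R,3S,4R)-4-[(2S)-1-(benzyloxy)-3-hydroxypropan-2-yl]-3-(hydroxymethyl)-2-methylcyclopentan-1-ol
Product: 14 (1S,2R,3S,4R)-4-[(2R)-1-(benzyloxy)-3-[(tert-butyldimethylsilyl)oxy]propan-2-yl]-3-{[(tert-butyldimethylsilyl)oxy]methyl}-2-methylcyclopentan-1-ol
Conditions: TBSCl (2.1 equiv), imidazole, CH2Cl2, −20 → 0 °C
Reagents that add atoms: tert-butyldimethylsilyl chloride, CC(C)(C)[Si](C)(C)Cl
Why: selective silylation of the two primary hydroxyls (the ones that are free in the target) in the presence of the hindered secondary cyclopentanol.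

Step 9
Reactants: 14 (1S,2R,3S,4R)-4-[(2R)-1-(benzyloxy)-3-[(tert-butyldimethylsilyl)oxy]propan-2-yl]-3-{[(tert-butyldimethylsilyl)oxy]methyl}-2-methylcyclopentan-1-ol
Product: 15 (1S,2R,3S,4R)-4-[(2R)-1-[(tert-butyldimethylsilyl)oxy]-3-hydroxypropan-2-yl]-3-{[(tert-butyldimethylsilyl)oxy]methyl}-2-methylcyclopentan-1-ol
Conditions: H2 (1 atm), Pd(OH)2/C, EtOAc, rt
Reagents that add atoms: none
Why: hydrogenolysis of the benzyl ether under neutral conditions that leave the silyl ethers in place, freeing exactly the two hydroxyls that are acylated in the target.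

Step 10
Reactants: 16 (E)-but-2-enal
Product: 17 (Z)-2-iodobut-2-enal
Conditions: I2, K2CO3, DMAP (cat.), THF/H2O, rt
Reagents that add atoms: iodine, II
Why: amine-catalysed α-iodination of an enal (conjugate addition, iodination, elimination), which gives the isomer with CHO trans to CH3.

Step 11
Reactants: 17 (Z)-2-iodobut-2-enal
Product: 18 (Z)-2-iodo-1,1-dimethoxybut-2-ene
Conditions: HC(OMe)3, MeOH, p-TsOH (cat.), rt
Reagents that add atoms: trimethyl orthoformate, COC(OC)OC
Why: acid-catalysed acetalisation masks the future enal carbonyl against organolithium, base and phosphine reagents.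

Step 12
Reactants: 18 (Z)-2-iodo-1,1-dimethoxybut-2-ene (2.5 equiv); 19 5,6-dihydro-2H-pyran-2-one
Product: 22 (4S)-4-[(2E)-1,1-dimethoxybut-2-en-2-yl]oxan-2-one, via alkenyllithium 20 (not isolated), via lithium alkenylborate 21 (not isolated)
Conditions: t-BuLi (2 equiv per 18), Et2O, −78 °C; B(OMe)3, −78 °C → rt; then 19, Rh(acac)(C2H4)2 (3 mol %), (S)-BINAP, dioxane/H2O, 100 °C
Reagents that add atoms: none
Why: iodine–lithium exchange and boration with retention of alkene geometry, then Rh/BINAP asymmetric 1,4-addition to the unsaturated δ-lactone, which should set the S centre under ligand control and place CH3 cis to the new C–C bond (the future E-enal).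

Step 13
Reactants: 22 (4S)-4-[(2E)-1,1-dimethoxybut-2-en-2-yl]oxan-2-one
Product: 25 (3S,4E)-4-(dimethoxymethyl)-3-{2-[(triethylsilyl)oxy]ethyl}hex-4-enoic acid, via potassium hydroxy carboxylate 23 (not isolated), via bis-silyl ester 24 (not isolated)
Conditions: KOH (1.05 equiv), THF/H2O, rt; concentration; TESCl (2.5 equiv), imidazole, DMF, 0 °C; then K2CO3 (cat.), MeOH/H2O, 0 °C; pH 5 buffer
Reagents that add atoms: potassium hydroxide, [K+].[OH-]; chlorotriethylsilane, CC[Si](Cl)(CC)CC
Why: saponification of the δ-lactone, silylation of both oxygens and selective hydrolysis of the labile silyl ester, which keeps the δ-hydroxyl masked so that it cannot relactonise.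

Step 14
Reactants: 15 (1S,2R,3S,4R)-4-[(2R)-1-[(tert-butyldimethylsilyl)oxy]-3-hydroxypropan-2-yl]-3-{[(tert-butyldimethylsilyl)oxy]methyl}-2-methylcyclopentan-1-ol; 25 (3S,4E)-4-(dimethoxymethyl)-3-{2-[(triethylsilyl)oxy]ethyl}hex-4-enoic acid (2.4 equiv)
Product: 26 (1R,2R,3S,4R)-3-{[(tert-butyldimethylsilyl)oxy]methyl}-4-[(2R)-1-[(tert-butyldimethylsilyl)oxy]-3-{[(3S,4E)-4-(dimethoxymethyl)-3-{2-[(triethylsilyl)oxy]ethyl}hex-4-enoyl]oxy}propan-2-yl]-2-methylcyclopentyl (3S,4E)-4-(dimethoxymethyl)-3-{2-[(triethylsilyl)oxy]ethyl}hex-4-enoate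
Conditions: PPh3, DIAD, toluene, 0 °C → rt
Reagents that add atoms: none
Why: double Mitsunobu esterification in which the primary hydroxyl is acylated and the ring carbinol is acylated with SN2 inversion, the carboxylate entering anti to the cis-methyl group to give the R-configured ester trans to methyl.

Step 15
Reactants: 26 (the bis-TES diester from step 14)
Product: 27 (1R,2R,3S,4R)-3-{[(tert-butyldimethylsilyl)oxy]methyl}-4-[(2R)-1-[(tert-butyldimethylsilyl)oxy]-3-{[(3S,4E)-4-(dimethoxymethyl)-3-(2-oxoethyl)hex-4-enoyl]oxy}propan-2-yl]-2-methylcyclopentyl (3S,4E)-4-(dimethoxymethyl)-3-(2-oxoethyl)hex-4-enoate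
Conditions: (COCl)2, DMSO, CH2Cl2, −78 → −40 °C; Et3N, −78 → 0 °C
Reagents that add atoms: none
Why: Swern conditions convert primary triethylsilyl ethers directly into aldehydes while TBS ethers are inert, so no free δ-hydroxy ester, which could lactonise and expel the core, is ever liberated.

Step 16
Reactants: 27 (the bis-acetal dialdehyde from step 15)
Product: 28 (1R,2R,3S,4R)-4-[(2S)-1-{[(3S,4E)-4-formyl-3-(2-oxoethyl)hex-4-enoyl]oxy}-3-hydroxypropan-2-yl]-3-(hydroxymethyl)-2-methylcyclopentyl (3S,4E)-4-formyl-3-(2-oxoethyl)hex-4-enoate (CNP0192766.1)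
Conditions: aq. HF (48 %)/MeCN (1:19), 0 °C; solid NaHCO3
Reagents that add atoms: water, O
Why: one mildly acidic operation hydrolyses both unsaturated dimethyl acetals and cleaves both primary TBS ethers; base is avoided because a 1,3-acyl shift between the two CH2O arms would epimerise the side-chain stereocentre.

**Compound list**
1 | furan-2(5H)-one | O=C1OCC=C1 | starting material
2 | (4R)-4-ethenyloxolan-2-one | O=C1C[C@H](C=C)CO1 | intermediate
3 | (3S,4S)-4-ethenyl-3-methyloxolan-2-one | O=C1[C@@H](C)[C@H](C=C)CO1 | intermediate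
4 | (3S,4S)-4-(hydroxymethyl)-3-methylhex-5-en-2-one | CC(=O)[C@@H](C)[C@H](C=C)CO | intermediate
5 | benzyl (triphenyl-λ5-phosphanylidene)acetate | O=C(OCc1ccccc1)C=P(c1ccccc1)(c1ccccc1)c1ccccc1 | starting material
6 | benzyl chloromethyl ether | ClCOCc1ccccc1 | starting material
7 | benzyl 3-(benzyloxy)-2-(triphenyl-λ5-phosphanylidene)propanoate | O=C(OCc1ccccc1)C(COCc1ccccc1)=P(c1ccccc1)(c1ccccc1)c1ccccc1 | intermediate
8 | (2S,3S)-2-(hydroxymethyl)-3-methyl-4-oxopentanal | CC(=O)[C@@H](C)[C@H](C=O)CO | intermediate (not isolated)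
9 | benzyl (2E,4S,5S)-2-[(benzyloxy)methyl]-4-(hydroxymethyl)-5-methyl-6-oxohept-2-enoate | CC(=O)[C@@H](C)[C@H](/C=C(\COCc1ccccc1)C(=O)OCc1ccccc1)CO | intermediate
10 | benzyl 3-(benzyloxy)-2-[(1R,2S)-2-(hydroxymethyl)-3-methyl-4-oxocyclopentyl]propanoate (epimers at chain C-2 and ring C-3) | O=C(OCc1ccccc1)C(COCc1ccccc1)[C@@H]1CC(=O)C(C)[C@H]1CO | intermediate (not isolated)
11 | (4R,4aR,7R,7aS)-4-[(benzyloxy)methyl]-7-methylhexahydrocyclopenta[c]pyran-3,6-dione | c1ccccc1COC[C@H](C(=O)O2)[C@@H]1CC(=O)[C@H](C)[C@H]1C2 | intermediate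
12 | (4R,4aR,6S,7R,7aS)-4-[(benzyloxy)methyl]-6-hydroxy-7-methylhexahydrocyclopenta[c]pyran-3(1H)-one | c1ccccc1COC[C@H](C(=O)O2)[C@@H]1C[C@H](O)[C@H](C)[C@H]1C2 | intermediate (not isolated)
13 | (1S,2R,3S,4R)-4-[(2S)-1-(benzyloxy)-3-hydroxypropan-2-yl]-3-(hydroxymethyl)-2-methylcyclopentan-1-ol | c1ccccc1COC[C@H](CO)[C@@H]1C[C@H](O)[C@H](C)[C@H]1CO | intermediate
14 | (1S,2R,3S,4R)-4-[(2R)-1-(benzyloxy)-3-[(tert-butyldimethylsilyl)oxy]propan-2-yl]-3-{[(tert-butyldimethylsilyl)oxy]methyl}-2-methylcyclopentan-1-ol | c1ccccc1COC[C@H](CO[Si](C)(C)C(C)(C)C)[C@@H]1C[C@H](O)[C@H](C)[C@H]1CO[Si](C)(C)C(C)(C)C | intermediate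
15 | (1S,2R,3S,4R)-4-[(2R)-1-[(tert-butyldimethylsilyl)oxy]-3-hydroxypropan-2-yl]-3-{[(tert-butyldimethylsilyl)oxy]methyl}-2-methylcyclopentan-1-ol | OC[C@H](CO[Si](C)(C)C(C)(C)C)[C@@H]1C[C@H](O)[C@H](C)[C@H]1CO[Si](C)(C)C(C)(C)C | intermediate
16 | (E)-but-2-enal | C/C=C/C=O | starting material
17 | (Z)-2-iodobut-2-enal | C/C=C(\I)C=O | intermediate
18 | (Z)-2-iodo-1,1-dimethoxybut-2-ene | C/C=C(\I)C(OC)OC | intermediate
19 | 5,6-dihydro-2H-pyran-2-one | O=C1C=CCCO1 | starting material
20 | [(2E)-1,1-dimethoxybut-2-en-2-yl]lithium | C/C=C(\[Li])C(OC)OC | intermediate (not isolated)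
21 | lithium [(2E)-1,1-dimethoxybut-2-en-2-yl]trimethoxyborate | C/C=C(\[B-](OC)(OC)OC)C(OC)OC.[Li+] | intermediate (not isolated)
22 | (4S)-4-[(2E)-1,1-dimethoxybut-2-en-2-yl]oxan-2-one | C/C=C(/C(OC)OC)[C@H]1CCOC(=O)C1 | intermediate
23 | potassium (3S,4E)-4-(dimethoxymethyl)-3-(2-hydroxyethyl)hex-4-enoate | C/C=C(/C(OC)OC)[C@@H](CCO)CC(=O)[O-].[K+] | intermediate (not isolated)
24 | triethylsilyl (3S,4E)-4-(dimethoxymethyl)-3-{2-[(triethylsilyl)oxy]ethyl}hex-4-enoate | C/C=C(/C(OC)OC)[C@@H](CCO[Si](CC)(CC)CC)CC(=O)O[Si](CC)(CC)CC | intermediate (not isolated)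
25 | (3S,4E)-4-(dimethoxymethyl)-3-{2-[(triethylsilyl)oxy]ethyl}hex-4-enoic acid | C/C=C(/C(OC)OC)[C@@H](CCO[Si](CC)(CC)CC)CC(=O)O | intermediate
26 | bis-TES diester of 15 with two units of 25, ring carbinol inverted to R (full name in step 14) | C/C=C(/C(OC)OC)[C@@H](CCO[Si](CC)(CC)CC)CC(=O)OC[C@H](CO[Si](C)(C)C(C)(C)C)[C@@H]1C[C@@H](OC(=O)C[C@H](CCO[Si](CC)(CC)CC)/C(C(OC)OC)=C\C)[C@H](C)[C@H]1CO[Si](C)(C)C(C)(C)C | intermediate
27 | bis-acetal dialdehyde, core bis-TBS ether (full name in step 15) | C/C=C(/C(OC)OC)[C@@H](CC=O)CC(=O)OC[C@H](CO[Si](C)(C)C(C)(C)C)[C@@H]1C[C@@H](OC(=O)C[C@H](CC=O)/C(C(OC)OC)=C\C)[C@H](C)[C@H]1CO[Si](C)(C)C(C)(C)C | intermediate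
28 | CNP0192766.1 (full name in step 16) | C/C=C(/C=O)[C@@H](CC=O)CC(=O)OC[C@H](CO)[C@@H]1C[C@@H](OC(=O)C[C@H](CC=O)/C(C=O)=C\C)[C@H](C)[C@H]1CO | target

**Step count and risks**

Total step count: 16. Longest linear sequence: 11 (steps 1, 2, 3, 5, 6, 7, 8, 9, 14, 15, 16).

Steps most likely to fail:

1. Step 6. The cascade may stall or divert in three ways: loss of benzyloxide from the ester or lactone enolate followed by oxa-Michael capture by the ring CH2O– as a cyclic ether, incomplete closure of the trans-fused lactone, or erosion of the γ-stereocentre by vinylogous deprotonation before cyclisation. The fallback installs the CH2O arm after both rings exist and sets out from 4. Cross-metathesis of 4 with benzyl acrylate (Hoveyda–Grubbs II, CH2Cl2, 40 °C) should give benzyl (2E,4S,5S)-4-(hydroxymethyl)-5-methyl-6-oxohept-2-enoate F1, which carries no β-alkoxy group. The same KOt-Bu Michael/lactonisation should then give (4aS,7R,7aS)-7-methylhexahydrocyclopenta[c]pyran-3,6-dione F2. L-Selectride reduction (THF, −78 °C) should give (4aS,6S,7R,7aS)-6-hydroxy-7-methylhexahydrocyclopenta[c]pyran-3(1H)-one F3. Its alkoxide–enolate dianion (LDA, 2.2 equiv, THF, −78 °C) is alkylated at the lactone α-carbon with benzyl chloromethyl ether; re-enolisation and axial protonation (or DBU equilibration) should place the CH2OBn group equatorial. This returns to the route at 12, which is reduced with LiBH4 as in step 7.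

2. Step 14. Elimination toward the methyl-bearing carbon or sluggish displacement at the hindered ring carbinol may consume acid 25 without clean inversion. The fallback separates inversion from acylation and sets out from 14. A Mitsunobu reaction with 4-nitrobenzoic acid (PPh3, DIAD, toluene) should give (1R,2R,3S,4R)-4-[(2R)-1-(benzyloxy)-3-[(tert-butyldimethylsilyl)oxy]propan-2-yl]-3-{[(tert-butyldimethylsilyl)oxy]methyl}-2-methylcyclopentyl 4-nitrobenzoate F4. Methanolysis (K2CO3, MeOH) should give (1R,2R,3S,4R)-4-[(2R)-1-(benzyloxy)-3-[(tert-butyldimethylsilyl)oxy]propan-2-yl]-3-{[(tert-butyldimethylsilyl)oxy]methyl}-2-methylcyclopentan-1-ol F5. Hydrogenolysis (H2, Pd(OH)2/C, EtOAc) should give (1R,2R,3S,4R)-4-[(2R)-1-[(tert-butyldimethylsilyl)oxy]-3-hydroxypropan-2-yl]-3-{[(tert-butyldimethylsilyl)oxy]methyl}-2-methylcyclopentan-1-ol F6. Yamaguchi esterification of both hydroxyls with 25 (2,4,6-trichlorobenzoyl chloride, Et3N, then DMAP, toluene) proceeds with retention and returns to the route at 26.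

3. Step 5. The α-branched β-hydroxy aldehyde 8 may epimerise or dehydrate, and the disubstituted stabilised ylide may olefinate it only slowly. The fallback avoids any aldehyde and sets out from 7 and 4. Wittig reaction of 7 with paraformaldehyde (toluene, 60 °C) should give benzyl 2-[(benzyloxy)methyl]prop-2-enoate F7. Cross-metathesis of 4 with excess F7 (Hoveyda–Grubbs II, CH2Cl2, 40 °C) forms the trisubstituted (E)-enoate directly and returns to the route at 9.

Further compounds
F1 | step 6 | benzyl (2E,4S,5S)-4-(hydroxymethyl)-5-methyl-6-oxohept-2-enoate | CC(=O)[C@@H](C)[C@H](/C=C/C(=O)OCc1ccccc1)CO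
F2 | step 6 | (4aS,7R,7aS)-7-methylhexahydrocyclopenta[c]pyran-3,6-dione | O=C1C[C@@H]2CC(=O)[C@H](C)[C@H]2CO1
F3 | step 6 | (4aS,6S,7R,7aS)-6-hydroxy-7-methylhexahydrocyclopenta[c]pyran-3(1H)-one | O=C1C[C@@H]2C[C@H](O)[C@H](C)[C@H]2CO1
F4 | step 14 | (1R,2R,3S,4R)-4-[(2R)-1-(benzyloxy)-3-[(tert-butyldimethylsilyl)oxy]propan-2-yl]-3-{[(tert-butyldimethylsilyl)oxy]methyl}-2-methylcyclopentyl 4-nitrobenzoate | c1ccccc1COC[C@H](CO[Si](C)(C)C(C)(C)C)[C@@H]1C[C@@H](OC(=O)c2ccc(cc2)[N+](=O)[O-])[C@H](C)[C@H]1CO[Si](C)(C)C(C)(C)C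
F5 | step 14 | (1R,2R,3S,4R)-4-[(2R)-1-(benzyloxy)-3-[(tert-butyldimethylsilyl)oxy]propan-2-yl]-3-{[(tert-butyldimethylsilyl)oxy]methyl}-2-methylcyclopentan-1-ol | c1ccccc1COC[C@H](CO[Si](C)(C)C(C)(C)C)[C@@H]1C[C@@H](O)[C@H](C)[C@H]1CO[Si](C)(C)C(C)(C)C
F6 | step 14 | (1R,2R,3S,4R)-4-[(2R)-1-[(tert-butyldimethylsilyl)oxy]-3-hydroxypropan-2-yl]-3-{[(tert-butyldimethylsilyl)oxy]methyl}-2-methylcyclopentan-1-ol | OC[C@H](CO[Si](C)(C)C(C)(C)C)[C@@H]1C[C@@H](O)[C@H](C)[C@H]1CO[Si](C)(C)C(C)(C)C
F7 | step 5 | benzyl 2-[(benzyloxy)methyl]prop-2-enoate | C=C(COCc1ccccc1)C(=O)OCc1ccccc1
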